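**Plan**

Retrosynthesis: the C9 ester C–O bond, the C6–O bond (traced back to C6–B) and the C4=CH2 bond (traced back to C4=O) are cut first; C6–C7 and C5–C10 are then cut together, which opens both rings to an achiral trienone.
Locants: ring A = C10, C1, C2, C3, C4 (=CH2), C5; ring B = C5 (H), C6 (OH), C7 (isopropyl), C8, C9 (aroyloxy), C10 (methyl). The enabling feature is that four of the five stereocentres (C5, C6, C7, C10) are ring-B atoms, and ring B, with C9 read as an enol-ether carbon, is the [4+2] adduct of the diene C7=C8–C9=C10 and the alkene C5=C6, ring A being the bridge C1–C4 from C10 to C5.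
Forward: C7/C8 (3-methylbut-1-yne) is joined to the C9–C4 chain (adipate half-ester chloride), C10 gains its methyl carbon by α-methylenation, 1,4-hydrosilylation fixes the (Z)-dienol ether, and C5/C6 arrive as an ethynyl unit that is hydroborated. Rings A and B then close together in the intramolecular Diels–Alder step, followed by C4 methylenation, unmasking and reduction of C9, acylation and C–B oxidation.
Stereochemistry: the relative configuration at C5, C6, C7 and C10 is encoded in the three alkene geometries of the trienone; the absolute configuration comes from a chiral oxazaborolidinium Lewis acid on the C4 ketone; C9 is set by a reagent-controlled oxazaborolidine reduction; C6–OH arises from C6–B with retention.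

Key step: step 8

Remark: open-chain compounds are named by chain locants and ring compounds as decalins with the locants above (C5 and C10 are the fusion atoms); atoms are discussed by the decalin locants throughout, and the SMILES strings define the configurations meant.
Assumption: the C4 ketone is taken to bind the oxazaborolidinium ion as acrylates and cyclic enones do (boron on the lone pair next to C5, s-trans enone); the catalyst enantiomer that exposes the Si face of C5 is chosen by trial.

**Route**

Step 1
Reactants: 1 3-methylbut-1-yne; 2 methyl 6-chloro-6-oxohexanoate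
Product: 4 methyl (E)-9-methyl-6-oxodec-7-enoate, via alkenylzirconocene chloride 3 (not isolated)
Conditions: Cp2Zr(H)Cl (1.1 equiv), CH2Cl2, rt; then 2, CuBr·SMe2 (10 mol%), THF, 0 °C to rt
Reagents that add atoms: none
Why: Hydrozirconation adds Zr–H syn and anti-Markovnikov across the alkyne and so fixes the (E) geometry of C7=C8, and the copper-catalysed acylation of the alkenylzirconocene by the acid chloride proceeds with retention and leaves the methyl ester untouched, no stereocentre being formed.

Step 2
Reactants: 4 methyl (E)-9-methyl-6-oxodec-7-enoate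
Product: 6 methyl (E)-9-methyl-5-methylidene-6-oxodec-7-enoate, via Mannich base 5 (not isolated)
Conditions: (CH2O)n (3 equiv), iPr2NH2+ CF3CO2− (1.0 equiv), CF3CO2H (0.1 equiv), THF, 65 °C
Reagents that add atoms: formaldehyde (from paraformaldehyde), C=O
Why: Mannich-type α-methylenation, in which C10 is the only enolisable carbon next to the ketone, the iminium ion is attacked there and β-elimination of the amine from the Mannich base gives the 1,1-disubstituted enone, no stereocentre being formed.

Step 3
Reactants: 6 methyl (E)-9-methyl-5-methylidene-6-oxodec-7-enoate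
Product: 7 methyl (5E,7E)-5,9-dimethyl-6-{[tri(propan-2-yl)silyl]oxy}deca-5,7-dienoate
Conditions: iPr3SiH (1.1 equiv), Pt2[(CH2=CHSiMe2)2O]3 (0.5 mol%), toluene, 25–50 °C
Reagents that add atoms: triisopropylsilane, CC(C)[SiH](C(C)C)C(C)C
Why: Platinum-catalysed 1,4-hydrosilylation of the enone, in which hydride goes to the unsubstituted methylene terminus (C7 of the other arm is hindered by isopropyl) through the cisoid O=C9–C10=CH2 conformer, so that silyloxy and the new C10 methyl end up cis and the tether cis to C8, which is the (Z)-diene geometry required; no stereocentre is formed.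

Step 4
Reactants: 7 methyl (5E,7E)-5,9-dimethyl-6-{[tri(propan-2-yl)silyl]oxy}deca-5,7-dienoate
Product: 8 (5E,7E)-5,9-dimethyl-6-{[tri(propan-2-yl)silyl]oxy}deca-5,7-dienal
Conditions: iBu2AlH (1.05 equiv), CH2Cl2, −78 °C; MeOH, then aq. potassium sodium tartrate
Reagents that add atoms: none
Why: Partial reduction of the methyl ester by the aluminium hydride stops at the tetrahedral aluminium hemiacetal at −78 °C and releases the aldehyde (C4) on work-up, the silyl dienol ether being inert to the hydride and no stereocentre being formed.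

Step 5
Reactants: 8 (5E,7E)-5,9-dimethyl-6-{[tri(propan-2-yl)silyl]oxy}deca-5,7-dienal; 9 ethynylmagnesium bromide
Product: 10 (7E,9E)-7,11-dimethyl-8-{[tri(propan-2-yl)silyl]oxy}dodeca-7,9-dien-1-yn-3-ol (racemic)
Conditions: HC≡CMgBr (1.3 equiv), THF, −78 to 0 °C; aq. NH4Cl
Reagents that add atoms: none
Why: Grignard 1,2-addition of the acetylide to the aldehyde brings in C5 and C6 and gives the propargylic alcohol as a racemate, which is of no consequence because this carbinol carbon (C4) becomes a ketone in step 7.

Step 6
Reactants: 10 (7E,9E)-7,11-dimethyl-8-{[tri(propan-2-yl)silyl]oxy}dodeca-7,9-dien-1-yn-3-ol; 11 pinacolborane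
Product: 13 (1E,7E,9E)-7,11-dimethyl-1-(4,4,5,5-tetramethyl-1,3,2-dioxaborolan-2-yl)-8-{[tri(propan-2-yl)silyl]oxy}dodeca-1,7,9-trien-3-ol (racemic), via O-boryl ether 12 (not isolated)
Conditions: 11 (2.5 equiv), Cp2Zr(H)Cl (10 mol%), Et3N (10 mol%), CH2Cl2, 25–40 °C; aq. NH4Cl
Reagents that add atoms: none
Why: Zirconium-catalysed hydroboration of the terminal alkyne is a syn, anti-Markovnikov addition that gives the (E)-alkenylboronate (C5=C6), the hydroxyl being carried as its O-boryl ether until work-up and the hindered dienol ether not reacting.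

Step 7
Reactants: 13 (1E,7E,9E)-7,11-dimethyl-1-(4,4,5,5-tetramethyl-1,3,2-dioxaborolan-2-yl)-8-{[tri(propan-2-yl)silyl]oxy}dodeca-1,7,9-trien-3-ol
Product: 14 (1E,7E,9E)-7,11-dimethyl-1-(4,4,5,5-tetramethyl-1,3,2-dioxaborolan-2-yl)-8-{[tri(propan-2-yl)silyl]oxy}dodeca-1,7,9-trien-3-one
Conditions: Dess–Martin periodinane (1.3 equiv), NaHCO3, CH2Cl2, 0 °C; cold aq. Na2S2O3/NaHCO3; used at once
Reagents that add atoms: none
Why: Dess–Martin oxidation of the allylic alcohol under bicarbonate buffer at 0 °C should leave the C–B bond, the alkene geometries and the silyl dienol ether intact, and the trienone is carried on immediately so that neither uncatalysed cyclisation nor a 1,5-hydrogen shift of the (Z)-diene intervenes.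

Step 8
Reactants: 14 (1E,7E,9E)-7,11-dimethyl-1-(4,4,5,5-tetramethyl-1,3,2-dioxaborolan-2-yl)-8-{[tri(propan-2-yl)silyl]oxy}dodeca-1,7,9-trien-3-one
Product: 15 (5R,6S,7S,10R)-10-methyl-7-(propan-2-yl)-6-(4,4,5,5-tetramethyl-1,3,2-dioxaborolan-2-yl)-9-{[tri(propan-2-yl)silyl]oxy}-cis-decal-8-en-4-one
Conditions: 1-(2-methylphenyl)-3,3-diphenyltetrahydro-1H,3H-pyrrolo[1,2-c][1,3,2]oxazaborole (20 mol%; enantiomer chosen for the 5R,6S,7S,10R adduct), Tf2NH (18 mol%), CH2Cl2, −78 to −20 °C; Et3N quench
Reagents that add atoms: none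
Why: Proposed new method: the N-protonated oxazaborolidinium ion binds the C4 carbonyl oxygen and lowers the LUMO of the (E)-C5=C6 boryl enone, which adds suprafacially to the C7=C8–C9=C10 silyloxy diene in a concerted, asynchronous [4+2] cycloaddition that forms C6–C7 and C5–C10, the vacant boron p orbital making C5 electrophilic and so easing the tether-imposed bond from the nucleophilic C10 to C5. The closest known reactions are oxazaborolidinium-catalysed intramolecular Diels–Alder reactions of trienals, the same catalysts with 2-silyloxy dienes and enones, and thermal intramolecular Diels–Alder reactions of (Z)-dienes, which give only cis-fused bicycles; the combination of a tetrasubstituted (Z)-dienol ether terminus, a β-boryl enone and a chiral Lewis acid has not been shown. Ring B closes as the cyclohexene of the [4+2] itself (its atoms C5–C10 are the four diene and two dienophile carbons), and ring A closes as the six-membered tether ring C10–C1–C2–C3–C4–C5 of a type 1 intramolecular cycloaddition when C5–C10 forms, with the C4 carbonyl inside that ring. C10 and C5 become cis-fused because the tether is the inside substituent of C10 and can reach C5 only with C4 exo; C6 follows from the (E)-enone, which puts boron trans to C4; C7 follows from the (E)-C7=C8 bond, which puts isopropyl outside and hence cis to the outside C10 methyl and to boron; the absolute sense comes from the catalyst, which shields one face of the bound enone so that C10 adds to the Si face of C5. The step needs periselectivity over intramolecular Mukaiyama–Michael addition, over desilylation and over the uncatalysed racemic pathway, and it must outrun the 1,5-hydrogen shift of the (Z)-diene; the low temperature, the bulky triisopropylsilyl group, the non-nucleophilic triflimide counter-ion and the six-membered tether (against a seven-membered ring for the Michael pathway) are relied on for this.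

Step 9
Reactants: 15 (5R,6S,7S,10R)-10-methyl-7-(propan-2-yl)-6-(4,4,5,5-tetramethyl-1,3,2-dioxaborolan-2-yl)-9-{[tri(propan-2-yl)silyl]oxy}-cis-decal-8-en-4-one
Product: 16 (5S,6S,7S,10R)-10-methyl-4-methylidene-7-(propan-2-yl)-6-(4,4,5,5-tetramethyl-1,3,2-dioxaborolan-2-yl)-9-{[tri(propan-2-yl)silyl]oxy}-cis-decal-8-ene
Conditions: Cp2TiMe2 (2.5 equiv), toluene/THF, 65 °C, dark
Reagents that add atoms: dimethyltitanocene, C[Ti](C)(C1C=CC=C1)C1C=CC=C1
Why: Petasis methylenation, in which thermolysis of Cp2TiMe2 gives Cp2Ti=CH2 that converts the C4 ketone into the exocyclic alkene by [2+2] cycloaddition and cycloreversion under non-basic conditions, so that the C5 stereocentre next to the carbonyl is not epimerised and the boronate and silyl enol ether are untouched.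

Step 10
Reactants: 16 (5S,6S,7S,10R)-10-methyl-4-methylidene-7-(propan-2-yl)-6-(4,4,5,5-tetramethyl-1,3,2-dioxaborolan-2-yl)-9-{[tri(propan-2-yl)silyl]oxy}-cis-decal-8-ene
Product: 17 (5S,6S,7S,10R)-10-methyl-4-methylidene-7-(propan-2-yl)-6-(4,4,5,5-tetramethyl-1,3,2-dioxaborolan-2-yl)-cis-decalin-9-one
Conditions: Bu4NF (1.2 equiv), AcOH (1.2 equiv), THF, 0 °C
Reagents that add atoms: none
Why: Fluoride-induced cleavage of the silyl enol ether with acetic acid as proton source protonates C8 and releases the C9 ketone without forming a stereocentre, the buffered medium avoiding migration of the exocyclic alkene and loss of the boronate.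

Step 11
Reactants: 17 (5S,6S,7S,10R)-10-methyl-4-methylidene-7-(propan-2-yl)-6-(4,4,5,5-tetramethyl-1,3,2-dioxaborolan-2-yl)-cis-decalin-9-one
Product: 18 (5S,6S,7S,9R,10R)-10-methyl-4-methylidene-7-(propan-2-yl)-6-(4,4,5,5-tetramethyl-1,3,2-dioxaborolan-2-yl)-cis-decalin-9-ol
Conditions: (S)-1-methyl-3,3-diphenyltetrahydro-1H,3H-pyrrolo[1,2-c][1,3,2]oxazaborole (0.3 equiv), catecholborane (2 equiv), toluene, −40 to −20 °C; MeOH, then pH 7 buffer
Reagents that add atoms: none
Why: Corey–Bakshi–Shibata reduction, in which the (S)-oxazaborolidine binds the ketone oxygen on the lone pair beside the C8 methylene, away from quaternary C10, and passes hydride from coordinated catecholborane to the ring-B face opposite the C10 methyl, giving the 9R alcohol with hydroxyl cis to that methyl (equatorial in the chair with equatorial isopropyl), while catecholborane at low temperature does not hydroborate the exocyclic alkene.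

Step 12
Reactants: 18 (5S,6S,7S,9R,10R)-10-methyl-4-methylidene-7-(propan-2-yl)-6-(4,4,5,5-tetramethyl-1,3,2-dioxaborolan-2-yl)-cis-decalin-9-ol; 19 4-methoxybenzoyl chloride
Product: 20 (5S,6S,7S,9R,10R)-10-methyl-4-methylidene-7-(propan-2-yl)-6-(4,4,5,5-tetramethyl-1,3,2-dioxaborolan-2-yl)-cis-decalin-9-yl 4-methoxybenzoate
Conditions: 19 (2 equiv), Et3N (3 equiv), DMAP (0.3 equiv), CH2Cl2, 0 °C to rt
Reagents that add atoms: none
Why: DMAP-catalysed acylation (nucleophilic acyl substitution) of the secondary C9 alcohol, in which the C9–O bond is not broken so the configuration is retained, the boronate at C6 serving as a masked hydroxyl that cannot be acylated.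

Step 13
Reactants: 20 (5S,6S,7S,9R,10R)-10-methyl-4-methylidene-7-(propan-2-yl)-6-(4,4,5,5-tetramethyl-1,3,2-dioxaborolan-2-yl)-cis-decalin-9-yl 4-methoxybenzoate
Product: 21 (5S,6S,7R,9R,10R)-6-hydroxy-10-methyl-4-methylidene-7-(propan-2-yl)-cis-decalin-9-yl 4-methoxybenzoate (CNP0107029.1)
Conditions: NaBO3·4H2O (5 equiv), THF/H2O (1:1), rt
Reagents that add atoms: sodium perborate (NaBO3·4H2O, dimeric peroxoborate), [Na+].[Na+].O[B-]1(O)OO[B-](O)(O)OO1
Why: Oxidation of the secondary alkylboronate by perborate, in which the peroxide adds to boron and C6 migrates from boron to oxygen with retention, giving the 6S alcohol cis to isopropyl, while the mild, weakly basic medium leaves the aryl ester and the exocyclic alkene intact.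

**Compound list**

1 | 3-methylbut-1-yne | CC(C)C#C | starting material
2 | methyl 6-chloro-6-oxohexanoate (adipic acid monomethyl ester chloride) | COC(=O)CCCCC(Cl)=O | starting material
3 | chlorobis(cyclopentadienyl)[(E)-3-methylbut-1-enyl]zirconium (not isolated) | CC(C)/C=C/[Zr](Cl)(C1C=CC=C1)C1C=CC=C1 | intermediate
4 | methyl (E)-9-methyl-6-oxodec-7-enoate | CC(C)/C=C/C(=O)CCCCC(=O)OC | intermediate
5 | methyl (E)-5-[(dipropan-2-ylamino)methyl]-9-methyl-6-oxodec-7-enoate (racemic, not isolated) | CC(C)/C=C/C(=O)C(CN(C(C)C)C(C)C)CCCC(=O)OC | intermediate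
6 | methyl (E)-9-methyl-5-methylidene-6-oxodec-7-enoate | CC(C)/C=C/C(=O)C(=C)CCCC(=O)OC | intermediate
7 | methyl (5E,7E)-5,9-dimethyl-6-{[tri(propan-2-yl)silyl]oxy}deca-5,7-dienoate | CC(C)/C=C/C(O[Si](C(C)C)(C(C)C)C(C)C)=C(/C)CCCC(=O)OC | intermediate
8 | (5E,7E)-5,9-dimethyl-6-{[tri(propan-2-yl)silyl]oxy}deca-5,7-dienal | CC(C)/C=C/C(O[Si](C(C)C)(C(C)C)C(C)C)=C(/C)CCCC=O | intermediate
9 | ethynylmagnesium bromide | C#C[Mg]Br | starting material
10 | (7E,9E)-7,11-dimethyl-8-{[tri(propan-2-yl)silyl]oxy}dodeca-7,9-dien-1-yn-3-ol (racemic) | CC(C)/C=C/C(O[Si](C(C)C)(C(C)C)C(C)C)=C(/C)CCCC(O)C#C | intermediate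
11 | pinacolborane (4,4,5,5-tetramethyl-1,3,2-dioxaborolane) | CC1(C)OBOC1(C)C | starting material
12 | O-(pinacolboryl) ether of 13 (racemic, not isolated) | CC(C)/C=C/C(O[Si](C(C)C)(C(C)C)C(C)C)=C(/C)CCCC(OB1OC(C)(C)C(C)(C)O1)/C=C/B1OC(C)(C)C(C)(C)O1 | intermediate
13 | (1E,7E,9E)-7,11-dimethyl-1-(4,4,5,5-tetramethyl-1,3,2-dioxaborolan-2-yl)-8-{[tri(propan-2-yl)silyl]oxy}dodeca-1,7,9-trien-3-ol (racemic) | CC(C)/C=C/C(O[Si](C(C)C)(C(C)C)C(C)C)=C(/C)CCCC(O)/C=C/B1OC(C)(C)C(C)(C)O1 | intermediate
14 | (1E,7E,9E)-7,11-dimethyl-1-(4,4,5,5-tetramethyl-1,3,2-dioxaborolan-2-yl)-8-{[tri(propan-2-yl)silyl]oxy}dodeca-1,7,9-trien-3-one (achiral trienone boronate) | CC(C)/C=C/C(O[Si](C(C)C)(C(C)C)C(C)C)=C(/C)CCCC(=O)/C=C/B1OC(C)(C)C(C)(C)O1 | intermediate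
15 | (5R,6S,7S,10R)-10-methyl-7-(propan-2-yl)-6-(4,4,5,5-tetramethyl-1,3,2-dioxaborolan-2-yl)-9-{[tri(propan-2-yl)silyl]oxy}-cis-decal-8-en-4-one (H5, C10 methyl, boron and isopropyl on one face) | O=C1CCC[C@]2(C)[C@H]1[C@@H](B3OC(C)(C)C(C)(C)O3)[C@@H](C(C)C)C=C2O[Si](C(C)C)(C(C)C)C(C)C | intermediate
16 | (5S,6S,7S,10R)-10-methyl-4-methylidene-7-(propan-2-yl)-6-(4,4,5,5-tetramethyl-1,3,2-dioxaborolan-2-yl)-9-{[tri(propan-2-yl)silyl]oxy}-cis-decal-8-ene | C=C1CCC[C@]2(C)[C@H]1[C@@H](B3OC(C)(C)C(C)(C)O3)[C@@H](C(C)C)C=C2O[Si](C(C)C)(C(C)C)C(C)C | intermediate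
17 | (5S,6S,7S,10R)-10-methyl-4-methylidene-7-(propan-2-yl)-6-(4,4,5,5-tetramethyl-1,3,2-dioxaborolan-2-yl)-cis-decalin-9-one | C=C1CCC[C@]2(C)[C@H]1[C@@H](B3OC(C)(C)C(C)(C)O3)[C@@H](C(C)C)CC2=O | intermediate
18 | (5S,6S,7S,9R,10R)-10-methyl-4-methylidene-7-(propan-2-yl)-6-(4,4,5,5-tetramethyl-1,3,2-dioxaborolan-2-yl)-cis-decalin-9-ol | C=C1CCC[C@]2(C)[C@H]1[C@@H](B3OC(C)(C)C(C)(C)O3)[C@@H](C(C)C)C[C@H]2O | intermediate
19 | 4-methoxybenzoyl chloride | COc1ccc(cc1)C(Cl)=O | starting material
20 | (5S,6S,7S,9R,10R)-10-methyl-4-methylidene-7-(propan-2-yl)-6-(4,4,5,5-tetramethyl-1,3,2-dioxaborolan-2-yl)-cis-decalin-9-yl 4-methoxybenzoate | C=C1CCC[C@]2(C)[C@H]1[C@@H](B3OC(C)(C)C(C)(C)O3)[C@@H](C(C)C)C[C@H]2OC(=O)c1ccc(OC)cc1 | intermediate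
21 | (5S,6S,7R,9R,10R)-6-hydroxy-10-methyl-4-methylidene-7-(propan-2-yl)-cis-decalin-9-yl 4-methoxybenzoate, systematically (1R,3R,4S,4aS,8aR)-4-hydroxy-8a-methyl-5-methylidene-3-(propan-2-yl)decahydronaphthalen-1-yl 4-methoxybenzoate | C=C1CCC[C@]2(C)[C@H]1[C@@H](O)[C@@H](C(C)C)C[C@H]2OC(=O)c1ccc(OC)cc1 | target

**Step count and risks**

Total step count: 13. Longest linear sequence: 13 steps (from 1 and 2 to 21).

Steps most likely to fail:

Step 8 (the step labelled as a proposed new method). The Lewis acid may desilylate the dienol ether or trigger a stepwise Mukaiyama–Michael closure faster than the cycloaddition. The strained cisoid (Z)-diene may react so slowly that warming is needed and the 1,5-hydrogen shift takes over. Face discrimination by the catalyst may be insufficient. Fallback with known chemistry: setting out from 14, the cyclisation is promoted by the achiral Lewis acid Me2AlCl (1.1 equiv, CH2Cl2, −78 to −20 °C), a Lewis-acid-promoted intramolecular Diels–Alder reaction of a trienone. The (Z)-diene geometry still enforces the cis ring fusion, so this should give the same adduct as a racemate, that is 15 together with its mirror image, the adduct ent-15 F1. Preparative chromatography on a chiral stationary phase separates the enantiomers and the route is rejoined at 15.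

Step 11. Both faces of the C9 ketone carry an axial neighbour (the C10 methyl on one side, C4 on the other), so the substrate's own bias may oppose the reagent and give poor facial selectivity, or hydride transfer to this neopentyl-type ketone may be too slow. Fallback: setting out from 16, the order of events and the mode of reduction are changed. The C–B bond is oxidised first with NaBO3·4H2O to the enol ether alcohol F2. Bu4NF/AcOH then releases the hydroxy ketone F3. Dissolving-metal reduction (Li, liquid NH3, THF, tBuOH, −78 °C) of F3, in which the configuration is set by protonation of the ketyl-derived carbanion under thermodynamic control, should favour the equatorial C9 carbinol and give the diol F4. The equatorial C9 hydroxyl is then acylated selectively with 19 (Et3N, DMAP, CH2Cl2, 0 °C), the C6 hydroxyl being axial and flanked by C5 and the isopropyl-bearing C7. The route is rejoined at the target 21.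

Step 2. The cross-conjugated dienone forms under hot, acidic ammonium conditions, where oligomerisation, conjugate addition of the amine or thermal degradation may consume it as it forms. Fallback: setting out from 4, the methylene is introduced stepwise under mild conditions. The kinetic enolate at C10 (lithium diisopropylamide, THF, −78 °C) is trapped with dimethylmethyleneammonium iodide to give the Mannich base F5. Quaternisation with MeI gives the ammonium iodide F6. Elimination with aqueous NaHCO3 in CH2Cl2 at 0 °C releases the dienone, which is taken directly into step 3. The route is rejoined at 6.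

Further compounds
F1 | step 8 | (5S,6R,7R,10S)-10-methyl-7-(propan-2-yl)-6-(4,4,5,5-tetramethyl-1,3,2-dioxaborolan-2-yl)-9-{[tri(propan-2-yl)silyl]oxy}-cis-decal-8-en-4-one (ent-15) | O=C1CCC[C@@]2(C)[C@@H]1[C@H](B3OC(C)(C)C(C)(C)O3)[C@H](C(C)C)C=C2O[Si](C(C)C)(C(C)C)C(C)C
F2 | step 11 | (5S,6S,7S,10R)-10-methyl-4-methylidene-7-(propan-2-yl)-9-{[tri(propan-2-yl)silyl]oxy}-cis-decal-8-en-6-ol | C=C1CCC[C@]2(C)[C@H]1[C@@H](O)[C@@H](C(C)C)C=C2O[Si](C(C)C)(C(C)C)C(C)C
F3 | step 11 | (5S,6S,7R,10R)-6-hydroxy-10-methyl-4-methylidene-7-(propan-2-yl)-cis-decalin-9-one | C=C1CCC[C@]2(C)[C@H]1[C@@H](O)[C@@H](C(C)C)CC2=O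
F4 | step 11 | (5S,6S,7R,9R,10R)-10-methyl-4-methylidene-7-(propan-2-yl)-cis-decalin-6,9-diol | C=C1CCC[C@]2(C)[C@H]1[C@@H](O)[C@@H](C(C)C)C[C@H]2O
F5 | step 2 | methyl (E)-5-[(dimethylamino)methyl]-9-methyl-6-oxodec-7-enoate (racemic) | CC(C)/C=C/C(=O)C(CN(C)C)CCCC(=O)OC
F6 | step 2 | [(E)-2-(4-methoxy-4-oxobutyl)-6-methyl-3-oxohept-4-enyl]trimethylammonium iodide (racemic) | CC(C)/C=C/C(=O)C(C[N+](C)(C)C)CCCC(=O)OC.[I-]
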